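**Strategy**

The isoflavan is disconnected at C3–C1' and C4–C4a, with C2 removed as well, so that C3–C4 becomes a two-carbon bridge between C1' of ring B and C4a of ring A. C3 is the only stereocentre, and its bond to C2 can be traced back to a C–B bond. A single palladium-catalysed conjunctive coupling of vinylboronic pinacol ester, the ring B aryllithium and the ring A aryl triflate forms both aryl–carbon bonds and sets C3. The precursors are a 2,6-dioxygenated, prenylated ring A triflate (methoxymethyl ethers at O7 and O8a) and a prenylated ring B bromide whose para-dimethoxy pair is the latent quinone. Boron is then homologated to C2, and the pyran ring is closed by etherification.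

Key step: step 10

**Remarks on the chemistry**

- Positions are given in isoflavan numbering (O1, C2, C3, C4, C4a to C8a; C1' to C6' in ring B). MOM = methoxymethyl. The target is (3R).
- Assumption: the (Sp,Sp) antipode of the ferrocenyl diphosphine is taken to give the (R)-boronate 19. If a model coupling shows the opposite sense, the mirror-image ligand is used with no other change.
- The formyl group is converted into the C4a oxygen in step 4, while the only alkene present is a monosubstituted vinyl group. The peracid-sensitive prenyl group is created afterwards by the Claisen shift in step 6.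
- O4' is carried as a MOM ether and later as an acetate, so the hydroxyquinone is released at the end by mild methanolysis instead of hydroxide attack on a methoxyquinone.
- KOSO2CF3 is added in step 10 to precipitate the bromide left by the lithium–bromine exchange, which would otherwise bind to palladium.

**Route**

Step 1
Reactants: 1 2-methylbut-3-en-2-ol
Product: 2 methyl 2-methylbut-3-en-2-yl carbonate
Conditions: n-BuLi, THF, −78 °C; ClCO2Me, −78 °C → rt
Reagents that add atoms: methyl chloroformate, COC(=O)Cl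
Why: O-acylation of the lithium alkoxide by the chloroformate (carbonate formation) is fast even for a tertiary allylic alcohol and gives the ionisable partner for both O-allylation steps.

Step 2
Reactants: 3 2,4,6-trihydroxybenzaldehyde
Product: 4 2-hydroxy-4,6-bis(methoxymethoxy)benzaldehyde
Conditions: MOMCl (2.1 equiv), i-Pr2NEt, CH2Cl2, 0 °C → rt
Reagents that add atoms: chloromethyl methyl ether, COCCl
Why: Williamson-type O-alkylation in which one ortho hydroxyl stays hydrogen-bonded to the formyl group and is the least nucleophilic, so two equivalents protect the later O7 and O8a and leave the later O5 free.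

Step 3
Reactants: 4 2-hydroxy-4,6-bis(methoxymethoxy)benzaldehyde; 2 methyl 2-methylbut-3-en-2-yl carbonate
Product: 5 2,4-bis(methoxymethoxy)-6-[(2-methylbut-3-en-2-yl)oxy]benzaldehyde
Conditions: Pd(PPh3)4 (3 mol %), THF, 4 Å MS, 0 °C → rt
Reagents that add atoms: none
Why: Tsuji–Trost O-allylation, in which zerovalent palladium ionises the carbonate with loss of CO2 and the phenoxide attacks the more substituted terminus of the 1,1-dimethylallyl palladium cation under kinetic control, giving the tertiary aryl ether.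

Step 4
Reactants: 5 2,4-bis(methoxymethoxy)-6-[(2-methylbut-3-en-2-yl)oxy]benzaldehyde
Product: 7 2,4-bis(methoxymethoxy)-6-[(2-methylbut-3-en-2-yl)oxy]phenol, via aryl formate 6 (not isolated)
Conditions: mCPBA (1.2 equiv), NaHCO3, CH2Cl2, 0 °C; then K2CO3 (cat.), MeOH, rt
Reagents that add atoms: 3-chloroperoxybenzoic acid, O=C(OO)c1cccc(Cl)c1
Why: Baeyer–Villiger (Dakin-type) oxidation, in which the 2,4,6-trioxygenated aryl group migrates readily in the Criegee intermediate while the only alkene, a monosubstituted vinyl group on a quaternary carbon, is epoxidised far more slowly by the buffered peracid; the formate is then removed by methanolysis.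

Step 5
Reactants: 7 2,4-bis(methoxymethoxy)-6-[(2-methylbut-3-en-2-yl)oxy]phenol
Product: 8 2,4-bis(methoxymethoxy)-6-[(2-methylbut-3-en-2-yl)oxy]phenyl trifluoromethanesulfonate
Conditions: Tf2O, pyridine, CH2Cl2, −20 → 0 °C
Reagents that add atoms: trifluoromethanesulfonic anhydride, O=S(=O)(OS(=O)(=O)C(F)(F)F)C(F)(F)F
Why: O-sulfonylation of the phenol, which tolerates two ortho substituents, with pyridine and low temperature keeping the tertiary allylic ether and the acetals intact.

Step 6
Reactants: 8 2,4-bis(methoxymethoxy)-6-[(2-methylbut-3-en-2-yl)oxy]phenyl trifluoromethanesulfonate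
Product: 10 2-methoxy-4,6-bis(methoxymethoxy)-3-(3-methylbut-2-en-1-yl)phenyl trifluoromethanesulfonate (ring A triflate, triflate on C4a), via hydroxyaryl triflate 9 (not isolated)
Conditions: xylene, 130 °C; then DMF, K2CO3, MeI, rt
Reagents that add atoms: iodomethane, CI
Why: Aromatic Claisen rearrangement of the 1,1-dimethylallyl ether delivers a normal prenyl group to C6, the only free ortho position of O5 because C4a carries the triflate, and the phenol set free is methylated in the same flask (Williamson ether synthesis) before any sulfonyl transfer can occur.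

Step 7
Reactants: 11 2,5-dimethoxyphenol
Product: 12 4-bromo-2,5-dimethoxyphenol
Conditions: NBS (1.0 equiv), MeCN, 0 °C
Reagents that add atoms: N-bromosuccinimide, O=C1CCC(=O)N1Br
Why: Electrophilic aromatic bromination goes to the position para to the hydroxyl and ortho to a methoxy group, which is the most activated and less hindered than the position between OH and OMe.

Step 8
Reactants: 12 4-bromo-2,5-dimethoxyphenol; 2 methyl 2-methylbut-3-en-2-yl carbonate
Product: 13 1-bromo-2,5-dimethoxy-4-[(2-methylbut-3-en-2-yl)oxy]benzene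
Conditions: Pd(PPh3)4 (3 mol %), THF, 4 Å MS, 0 °C → rt
Reagents that add atoms: none
Why: Tsuji–Trost O-allylation at the more substituted allyl terminus as in step 3, with ionisation of the allylic carbonate by zerovalent palladium much faster at room temperature than insertion into the electron-rich aryl bromide.

Step 9
Reactants: 13 1-bromo-2,5-dimethoxy-4-[(2-methylbut-3-en-2-yl)oxy]benzene
Product: 15 1-bromo-2,5-dimethoxy-4-(methoxymethoxy)-3-(3-methylbut-2-en-1-yl)benzene (ring B bromide), via prenylphenol 14 (not isolated)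
Conditions: xylene, 130 °C; then CH2Cl2, i-Pr2NEt, MOMCl, 0 °C → rt
Reagents that add atoms: chloromethyl methyl ether, COCCl
Why: Aromatic Claisen rearrangement places the prenyl group on the only free ortho carbon (the future C3', the other ortho carbon bearing OMe), and the phenol (future O4') is then protected as its MOM ether by O-alkylation.

Step 10
Reactants: 15 1-bromo-2,5-dimethoxy-4-(methoxymethoxy)-3-(3-methylbut-2-en-1-yl)benzene; 16 2-ethenyl-4,4,5,5-tetramethyl-1,3,2-dioxaborolane (vinylboronic acid pinacol ester); 10 2-methoxy-4,6-bis(methoxymethoxy)-3-(3-methylbut-2-en-1-yl)phenyl trifluoromethanesulfonate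
Product: 19 2-[(1R)-1-[2,5-dimethoxy-4-(methoxymethoxy)-3-(3-methylbut-2-en-1-yl)phenyl]-2-[2-methoxy-4,6-bis(methoxymethoxy)-3-(3-methylbut-2-en-1-yl)phenyl]ethyl]-4,4,5,5-tetramethyl-1,3,2-dioxaborolane, via aryllithium 17 (not isolated), via lithium vinylboronate complex 18 (not isolated)
Conditions: t-BuLi (2.0 equiv), Et2O, −78 °C; 16, −78 °C → rt; evaporate, THF; KOSO2CF3 (2 equiv), Pd(OAc)2 (3 mol %), (Sp,Sp)-1,1'-bis[bis(3,5-dimethylphenyl)phosphino]-2,2'-bis[(R)-α-(dimethylamino)benzyl]ferrocene (3.6 mol %), 10, 60 °C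
Reagents that add atoms: none
Why: Lithium–bromine exchange gives aryllithium 17, which adds to boron of 16 to form the tetracoordinate vinylboronate 18; zerovalent palladium (from Pd(OAc)2 and the diphosphine) inserts into the C4a–O bond of triflate 10, the cationic divalent arylpalladium binds the vinyl group of 18 and triggers a 1,2-shift of ring B from boron to the boron-bearing carbon (future C3) anti to palladium, and reductive elimination joins C4a to the terminal carbon (C4). The closest known reaction type is the palladium-catalysed enantioselective conjunctive cross-coupling of vinylboron ate complexes with aryl triflates, established for aryl migrating groups; the triflate flanked by two ortho oxygens is a more hindered member of the same electrophile class. No ring is closed. The C3 stereocentre is under catalyst control: the chiral ferrocenyl diphosphine on palladium selects the alkene face that is activated, and the anti-periplanar migration then fixes the R configuration at the boron-bearing carbon. The step needs the metallate shift to win over direct transfer of ring B or vinyl from boron to palladium and over β-hydride elimination, and it needs aryl on the boron-bearing carbon with the electrophile on the CH2 terminus; the regiochemistry is inherent in the mechanism, and the chemoselectivity is secured by the electron-rich, readily migrating ring B aryl, the weakly coordinating triflate counter-ion, the wide-bite-angle ligand and removal of bromide as KBr.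

Step 11
Reactants: 19 2-[(1R)-1-[2,5-dimethoxy-4-(methoxymethoxy)-3-(3-methylbut-2-en-1-yl)phenyl]-2-[2-methoxy-4,6-bis(methoxymethoxy)-3-(3-methylbut-2-en-1-yl)phenyl]ethyl]-4,4,5,5-tetramethyl-1,3,2-dioxaborolane
Product: 21 (2R)-2-[2,5-dimethoxy-4-(methoxymethoxy)-3-(3-methylbut-2-en-1-yl)phenyl]-3-[2-methoxy-4,6-bis(methoxymethoxy)-3-(3-methylbut-2-en-1-yl)phenyl]propan-1-ol, via homologated boronate 20 (not isolated)
Conditions: BrCH2Cl (3 equiv), n-BuLi (2.5 equiv), THF, −78 °C → rt; then NaOH (aq., 2 M), H2O2 (30 %), 0 °C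
Reagents that add atoms: bromochloromethane, ClCBr; hydrogen peroxide, OO
Why: Matteson homologation, in which LiCH2Cl adds to boron and the benzylic carbon migrates to CH2 with loss of chloride and retention at C3, followed by oxidation of the primary C–B bond by alkaline peroxide, which does not epoxidise the isolated prenyl alkenes.

Step 12
Reactants: 21 (2R)-2-[2,5-dimethoxy-4-(methoxymethoxy)-3-(3-methylbut-2-en-1-yl)phenyl]-3-[2-methoxy-4,6-bis(methoxymethoxy)-3-(3-methylbut-2-en-1-yl)phenyl]propan-1-ol
Product: 22 (2R)-3-[4,6-dihydroxy-2-methoxy-3-(3-methylbut-2-en-1-yl)phenyl]-2-[4-hydroxy-2,5-dimethoxy-3-(3-methylbut-2-en-1-yl)phenyl]propan-1-ol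
Conditions: HCl (aq., 3 M)/MeOH, rt
Reagents that add atoms: none
Why: Acid-catalysed acetal exchange with methanol cleaves the three aryl MOM ethers, and dilute acid at room temperature with a short reaction time should spare the prenyl groups next to the freed phenols.

Step 13
Reactants: 22 (2R)-3-[4,6-dihydroxy-2-methoxy-3-(3-methylbut-2-en-1-yl)phenyl]-2-[4-hydroxy-2,5-dimethoxy-3-(3-methylbut-2-en-1-yl)phenyl]propan-1-ol
Product: 23 (3R)-3-[4-hydroxy-2,5-dimethoxy-3-(3-methylbut-2-en-1-yl)phenyl]-5-methoxy-6-(3-methylbut-2-en-1-yl)-3,4-dihydro-2H-chromen-7-ol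
Conditions: PPh3, DIAD, THF (0.02 M), 0 °C → rt
Reagents that add atoms: none
Why: Intramolecular Mitsunobu etherification, in which only O8a can reach the activated primary carbon C2 (six-membered ring, exo closure) whereas O7 and O4' cannot, and C3 is not a reacting centre, so its configuration is kept.

Step 14
Reactants: 23 (3R)-3-[4-hydroxy-2,5-dimethoxy-3-(3-methylbut-2-en-1-yl)phenyl]-5-methoxy-6-(3-methylbut-2-en-1-yl)-3,4-dihydro-2H-chromen-7-ol
Product: 24 (3R)-3-[4-acetoxy-2,5-dimethoxy-3-(3-methylbut-2-en-1-yl)phenyl]-5-methoxy-6-(3-methylbut-2-en-1-yl)-3,4-dihydro-2H-chromen-7-yl acetate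
Conditions: Ac2O, pyridine, DMAP (cat.), CH2Cl2, rt
Reagents that add atoms: acetic anhydride, CC(=O)OC(C)=O
Why: DMAP-catalysed O-acylation of both phenols lowers the electron density of ring A ahead of the oxidation and turns O4' into a group that becomes a very labile vinylogous anhydride once the quinone is formed.

Step 15
Reactants: 24 (3R)-3-[4-acetoxy-2,5-dimethoxy-3-(3-methylbut-2-en-1-yl)phenyl]-5-methoxy-6-(3-methylbut-2-en-1-yl)-3,4-dihydro-2H-chromen-7-yl acetate
Product: 25 (3R)-3-[4-acetoxy-3,6-dioxo-5-(3-methylbut-2-en-1-yl)cyclohexa-1,4-dien-1-yl]-5-methoxy-6-(3-methylbut-2-en-1-yl)-3,4-dihydro-2H-chromen-7-yl acetate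
Conditions: (NH4)2Ce(NO3)6 (2.5 equiv), MeCN/H2O, 0 °C
Reagents that add atoms: water, O
Why: Oxidative demethylation by tetravalent cerium, in which the para-dimethoxy pair at C2' and C5' of ring B is the most easily oxidised site, water adds at both carbons and two molecules of methanol leave to give the para-quinone, while ring A has no para-dioxygen pair and is deactivated by its acetate.

Step 16
Reactants: 25 (3R)-3-[4-acetoxy-3,6-dioxo-5-(3-methylbut-2-en-1-yl)cyclohexa-1,4-dien-1-yl]-5-methoxy-6-(3-methylbut-2-en-1-yl)-3,4-dihydro-2H-chromen-7-yl acetate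
Product: 26 2-hydroxy-5-[(3R)-7-hydroxy-5-methoxy-6-(3-methylbut-2-en-1-yl)-3,4-dihydro-2H-chromen-3-yl]-3-(3-methylbut-2-en-1-yl)cyclohexa-2,5-diene-1,4-dione (CNP0148998.1)
Conditions: K2CO3 (3 equiv), MeOH, 0 °C, argon; then aq. NaH2PO4
Reagents that add atoms: none
Why: Base-mediated transesterification (methanolysis) cleaves the quinonyl acetate and the aryl acetate at 0 °C, and the hydroxyquinone forms its anion at once, which should protect the C3–H centre and the prenylquinone from base-induced tautomerisation.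

**Compound list**

1 | 2-methylbut-3-en-2-ol | C=CC(C)(C)O | starting material
2 | methyl 2-methylbut-3-en-2-yl carbonate | C=CC(C)(C)OC(=O)OC | intermediate
3 | 2,4,6-trihydroxybenzaldehyde | O=Cc1c(O)cc(O)cc1O | starting material
4 | 2-hydroxy-4,6-bis(methoxymethoxy)benzaldehyde | O=Cc1c(O)cc(OCOC)cc1OCOC | intermediate
5 | 2,4-bis(methoxymethoxy)-6-[(2-methylbut-3-en-2-yl)oxy]benzaldehyde | O=Cc1c(OC(C)(C)C=C)cc(OCOC)cc1OCOC | intermediate
6 | 2,4-bis(methoxymethoxy)-6-[(2-methylbut-3-en-2-yl)oxy]phenyl formate | O=COc1c(OC(C)(C)C=C)cc(OCOC)cc1OCOC | intermediate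
7 | 2,4-bis(methoxymethoxy)-6-[(2-methylbut-3-en-2-yl)oxy]phenol | Oc1c(OC(C)(C)C=C)cc(OCOC)cc1OCOC | intermediate
8 | 2,4-bis(methoxymethoxy)-6-[(2-methylbut-3-en-2-yl)oxy]phenyl trifluoromethanesulfonate | C=CC(C)(C)Oc1cc(OCOC)cc(OCOC)c1OS(=O)(=O)C(F)(F)F | intermediate
9 | 2-hydroxy-4,6-bis(methoxymethoxy)-3-(3-methylbut-2-en-1-yl)phenyl trifluoromethanesulfonate | Oc1c(CC=C(C)C)c(OCOC)cc(OCOC)c1OS(=O)(=O)C(F)(F)F | intermediate
10 | 2-methoxy-4,6-bis(methoxymethoxy)-3-(3-methylbut-2-en-1-yl)phenyl trifluoromethanesulfonate (ring A triflate) | COc1c(CC=C(C)C)c(OCOC)cc(OCOC)c1OS(=O)(=O)C(F)(F)F | intermediate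
11 | 2,5-dimethoxyphenol | COc1ccc(OC)c(O)c1 | starting material
12 | 4-bromo-2,5-dimethoxyphenol | COc1cc(Br)c(OC)cc1O | intermediate
13 | 1-bromo-2,5-dimethoxy-4-[(2-methylbut-3-en-2-yl)oxy]benzene | COc1cc(Br)c(OC)cc1OC(C)(C)C=C | intermediate
14 | 4-bromo-3,6-dimethoxy-2-(3-methylbut-2-en-1-yl)phenol | COc1cc(Br)c(OC)c(CC=C(C)C)c1O | intermediate
15 | 1-bromo-2,5-dimethoxy-4-(methoxymethoxy)-3-(3-methylbut-2-en-1-yl)benzene (ring B bromide) | COc1cc(Br)c(OC)c(CC=C(C)C)c1OCOC | intermediate
16 | 2-ethenyl-4,4,5,5-tetramethyl-1,3,2-dioxaborolane (vinylboronic acid pinacol ester) | C=CB1OC(C)(C)C(C)(C)O1 | starting material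
17 | [2,5-dimethoxy-4-(methoxymethoxy)-3-(3-methylbut-2-en-1-yl)phenyl]lithium | [Li]c1cc(OC)c(OCOC)c(CC=C(C)C)c1OC | intermediate
18 | lithium [2,5-dimethoxy-4-(methoxymethoxy)-3-(3-methylbut-2-en-1-yl)phenyl](ethenyl)(pinacolato)borate | [Li+].C=C[B-]1(OC(C)(C)C(C)(C)O1)c1cc(OC)c(OCOC)c(CC=C(C)C)c1OC | intermediate
19 | 2-[(1R)-1-[2,5-dimethoxy-4-(methoxymethoxy)-3-(3-methylbut-2-en-1-yl)phenyl]-2-[2-methoxy-4,6-bis(methoxymethoxy)-3-(3-methylbut-2-en-1-yl)phenyl]ethyl]-4,4,5,5-tetramethyl-1,3,2-dioxaborolane | COc1c(CC=C(C)C)c(OCOC)cc(OCOC)c1C[C@@H](B1OC(C)(C)C(C)(C)O1)c1cc(OC)c(OCOC)c(CC=C(C)C)c1OC | intermediate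
20 | 2-[(2R)-2-[2,5-dimethoxy-4-(methoxymethoxy)-3-(3-methylbut-2-en-1-yl)phenyl]-3-[2-methoxy-4,6-bis(methoxymethoxy)-3-(3-methylbut-2-en-1-yl)phenyl]propyl]-4,4,5,5-tetramethyl-1,3,2-dioxaborolane | COc1c(CC=C(C)C)c(OCOC)cc(OCOC)c1C[C@@H](CB1OC(C)(C)C(C)(C)O1)c1cc(OC)c(OCOC)c(CC=C(C)C)c1OC | intermediate
21 | (2R)-2-[2,5-dimethoxy-4-(methoxymethoxy)-3-(3-methylbut-2-en-1-yl)phenyl]-3-[2-methoxy-4,6-bis(methoxymethoxy)-3-(3-methylbut-2-en-1-yl)phenyl]propan-1-ol | COc1c(CC=C(C)C)c(OCOC)cc(OCOC)c1C[C@@H](CO)c1cc(OC)c(OCOC)c(CC=C(C)C)c1OC | intermediate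
22 | (2R)-3-[4,6-dihydroxy-2-methoxy-3-(3-methylbut-2-en-1-yl)phenyl]-2-[4-hydroxy-2,5-dimethoxy-3-(3-methylbut-2-en-1-yl)phenyl]propan-1-ol | COc1c(CC=C(C)C)c(O)cc(O)c1C[C@@H](CO)c1cc(OC)c(O)c(CC=C(C)C)c1OC | intermediate
23 | (3R)-3-[4-hydroxy-2,5-dimethoxy-3-(3-methylbut-2-en-1-yl)phenyl]-5-methoxy-6-(3-methylbut-2-en-1-yl)-3,4-dihydro-2H-chromen-7-ol | COc1c(CC=C(C)C)c(O)cc2c1C[C@H](c1cc(OC)c(O)c(CC=C(C)C)c1OC)CO2 | intermediate
24 | (3R)-3-[4-acetoxy-2,5-dimethoxy-3-(3-methylbut-2-en-1-yl)phenyl]-5-methoxy-6-(3-methylbut-2-en-1-yl)-3,4-dihydro-2H-chromen-7-yl acetate | COc1c(CC=C(C)C)c(OC(C)=O)cc2c1C[C@H](c1cc(OC)c(OC(C)=O)c(CC=C(C)C)c1OC)CO2 | intermediate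
25 | (3R)-3-[4-acetoxy-3,6-dioxo-5-(3-methylbut-2-en-1-yl)cyclohexa-1,4-dien-1-yl]-5-methoxy-6-(3-methylbut-2-en-1-yl)-3,4-dihydro-2H-chromen-7-yl acetate | COc1c(CC=C(C)C)c(OC(C)=O)cc2c1C[C@H](C1=CC(=O)C(OC(C)=O)=C(CC=C(C)C)C1=O)CO2 | intermediate
26 | 2-hydroxy-5-[(3R)-7-hydroxy-5-methoxy-6-(3-methylbut-2-en-1-yl)-3,4-dihydro-2H-chromen-3-yl]-3-(3-methylbut-2-en-1-yl)cyclohexa-2,5-diene-1,4-dione | COc1c(CC=C(C)C)c(O)cc2c1C[C@H](C1=CC(=O)C(O)=C(CC=C(C)C)C1=O)CO2 | target

**Count**

Total step count: 16.
Longest linear sequence: 12 steps (from 3 through steps 2 to 6 and 10 to 16).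

**Steps most likely to fail**

1. Step 10. Oxidative addition and alkene binding at a palladium centre flanked by the C5 methoxy and C8a MOM-oxy groups may be slow. Direct transfer of ring B or vinyl from boron to palladium (biaryl or styrene formation), β-hydride elimination to an alkenylboronate, or loss of face selectivity could then take over. The fallback separates the stereocentre from the hindered coupling and sets out from 15 and 10. Suzuki–Miyaura vinylation of 15 with 16 (Pd(PPh3)4, K2CO3, dioxane/H2O, 85 °C) should give 1-ethenyl-2,5-dimethoxy-4-(methoxymethoxy)-3-(3-methylbut-2-en-1-yl)benzene F1. Platinum-catalysed enantioselective diboration of its terminal alkene (B2pin2, Pt(dba)3, TADDOL-derived phosphonite of the appropriate antipode, THF, 60 °C; the trisubstituted prenyl alkenes are inert) should give 2,2'-[(1R)-1-[2,5-dimethoxy-4-(methoxymethoxy)-3-(3-methylbut-2-en-1-yl)phenyl]ethane-1,2-diyl]bis(4,4,5,5-tetramethyl-1,3,2-dioxaborolane) F2. Site-selective Suzuki–Miyaura coupling of the primary C–B bond of F2 with triflate 10 (Pd(OAc)2, RuPhos, K3PO4, THF/H2O, 70 °C), a ligand system suited to di-ortho-substituted electrophiles, leaves the benzylic boronate in place and comes back to the route at 19.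

2. Step 15. The one-electron oxidant may not stop at ring B: attack on ring A despite its acetate, oxidative dimerisation at C6', or oxidation of the trisubstituted alkenes could compete, and the acidic medium may hydrolyse the acetates early. The fallback sets out from 24 and replaces the chemical oxidant by anodic oxidation at controlled potential in methanol (undivided cell, carbon anode, LiClO4, 2,6-lutidine, 0 °C). This two-electron process should stop at the quinone bis(dimethyl ketal), (3R)-3-[4-acetoxy-3,3,6,6-tetramethoxy-5-(3-methylbut-2-en-1-yl)cyclohexa-1,4-dien-1-yl]-5-methoxy-6-(3-methylbut-2-en-1-yl)-3,4-dihydro-2H-chromen-7-yl acetate F4, which is shielded from further oxidation. Mild ketal hydrolysis (aqueous acetic acid, THF, rt) then comes back to the route at 25.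

3. Step 12. Protic acid may promote cyclisation of either ortho-prenylphenol (O7 onto the C6 prenyl group, O4' onto the C3' prenyl group) to a 2,2-dimethylchroman, or addition of methanol to the prenyl alkenes, before all three acetals are cleaved. The fallback sets out from 21 and exchanges the acetals under non-protic conditions with Me3SiOSO2CF3 and 2,2'-bipyridyl (CH2Cl2, 0 °C), which converts aryl MOM ethers into aryl trimethylsilyl ethers and also silylates the primary alcohol. This should give [(2R)-2-[2,5-dimethoxy-3-(3-methylbut-2-en-1-yl)-4-(trimethylsilyloxy)phenyl]-3-[2-methoxy-3-(3-methylbut-2-en-1-yl)-4,6-bis(trimethylsilyloxy)phenyl]propoxy]trimethylsilane F3. Brief methanolysis (K2CO3 cat., MeOH, 0 °C) removes the four silyl groups and comes back to the route at 22.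

**Further compounds**

F1 | step 10 | 1-ethenyl-2,5-dimethoxy-4-(methoxymethoxy)-3-(3-methylbut-2-en-1-yl)benzene | C=Cc1cc(OC)c(OCOC)c(CC=C(C)C)c1OC
F2 | step 10 | 2,2'-[(1R)-1-[2,5-dimethoxy-4-(methoxymethoxy)-3-(3-methylbut-2-en-1-yl)phenyl]ethane-1,2-diyl]bis(4,4,5,5-tetramethyl-1,3,2-dioxaborolane) | CC1(C)OB(C[C@@H](B2OC(C)(C)C(C)(C)O2)c2cc(OC)c(OCOC)c(CC=C(C)C)c2OC)OC1(C)C
F3 | step 12 | [(2R)-2-[2,5-dimethoxy-3-(3-methylbut-2-en-1-yl)-4-(trimethylsilyloxy)phenyl]-3-[2-methoxy-3-(3-methylbut-2-en-1-yl)-4,6-bis(trimethylsilyloxy)phenyl]propoxy]trimethylsilane | COc1c(CC=C(C)C)c(O[Si](C)(C)C)cc(O[Si](C)(C)C)c1C[C@@H](CO[Si](C)(C)C)c1cc(OC)c(O[Si](C)(C)C)c(CC=C(C)C)c1OC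
F4 | step 15 | (3R)-3-[4-acetoxy-3,3,6,6-tetramethoxy-5-(3-methylbut-2-en-1-yl)cyclohexa-1,4-dien-1-yl]-5-methoxy-6-(3-methylbut-2-en-1-yl)-3,4-dihydro-2H-chromen-7-yl acetate | COc1c(CC=C(C)C)c(OC(C)=O)cc2c1C[C@H](C1=CC(OC)(OC)C(OC(C)=O)=C(CC=C(C)C)C1(OC)OC)CO2
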